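## The problem

Locants used throughout (germacrane style): the ten-membered ring is C1–C10 with the double bond C1=C10. C4 is the carbinol carbon (methyl C15) and C6 carries the angelate. C7 and C8 are shared with the lactone (O–C8, C7, C11, C12; exocyclic C13), and C14 is the CH2OAc carbon on C10.

1. The compound is a cyclodecene trans-fused at C7–C8 to an α-methylene-γ-butyrolactone. A strained medium ring therefore has to be closed next to very reactive functionality.
2. The only ring double bond is trisubstituted, with the ring carbons C2 and C9 cis and C14 trans to C2. Forming it in the ring-closing event asks one step to handle ring strain, steric hindrance and geometry together.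
3. C6 (R), C7 (S) and C8 (R) are contiguous. C8 can control C7 through the five-membered ring, and C7 can control C6. C4 (S) is insulated by C5H2 and needs its own source.
4. Several groups rule out strong base, strong acid and hydride late in the route. They are the methylene lactone (a Michael acceptor, whose C7–H turns acidic as soon as C6 or C8 is a carbonyl), the angelate (Z to E), the allylic acetate and the tertiary alcohol.
5. The feature that opens the plan is the triad C1=C10–C14–OAc. It is the 1,3-transposed image of C1(OAc)–C10(=C14H2). Because C14 lies trans to C2, it is the isomer that both a chair [3,3] shift and the cis preference of a cyclodecene deliver.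
6. C10 can therefore enter the ring closure as the sp2 carbon of a 2-bromoallyl group and C1 as an aldehyde. Neither the alkene geometry nor the configuration at C1 has to be controlled when the ring is made.

## Retrosynthesis

**25 ⇒ 24 ⇒ 23.** No C–C bond is cut. After removal of the C4 silyl ether (24), the C14–O bond is exchanged for a C1–O bond and C1=C10 for C10=C14. This leads to the secondary allylic acetate 23 with an exocyclic methylene group. The move takes the trisubstituted alkene out of the ring-closure problem, and it uses the acetate that the target needs anyway. The forward reaction, a reversible suprafacial 1,3-acetate shift, has to end at the more substituted, ring-cis alkene from either C1 epimer.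

**23 ⇒ 22 ⇒ 20.** The bond cut is C1–C10. The neighbouring cuts are worse. C1=C10 means metathesis to a hindered alkene. C9–C10 has no good polarity. C1–C2 needs a stereodefined trisubstituted vinyl halide. The chosen cut pairs an aldehyde (C1) with a simple 2-bromoalkene (C10) in 20. The precursor is monocyclic and has no alkene geometry to define. The forward reaction must only be chemoselective for the aldehyde, irreversible and tolerant of three ester groups.

**20 ⇒ 18 ⇒ 17 ⇒ 14.** The C1 aldehyde is carried as the isopropylidene end of a terpene chain (18) and is released by ozonolysis. The C4–OH is silylated so that it cannot trap the C1 aldehyde as a five-membered lactol. The angelate goes on the only secondary hydroxyl of diol 14, which gives 17.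

**14 ⇒ 4 + 12.** The bond cut is C6–C7. It joins a C10 piece and a C8 piece of equal weight. It also creates C6, C7 and the exocyclic C11=C13 in one operation, at a stage where neither C6 nor C8 is ever a carbonyl next to the acrylate. Having C8–O already acylated by C12 in butenolide 12 fixes the lactone regiochemistry (8,12 rather than 6,12). The forward allylation must attack C7 anti to the C9 chain and deliver the 6R carbinol.

**12 ⇒ 11 ⇒ 9 + 10, and 9 ⇒ 8 ⇒ 5 + 6.** The C7=C11 bond (ring-closing metathesis to a five-membered ring) and the C8–O–C12 ester bond are cut. This leads to alcohol 9 and commercial acid 10. Alcohol 9 has a single stereocentre (C8). It comes from acrolein 5 and 2,3-dibromopropene 6 (bond C8–C9) by way of racemate 8 and a kinetic resolution.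

**4 ⇒ 3 ⇒ 2 ⇒ 1.** The C1–C6/C15 part, together with a sacrificial C3 end, is the intact skeleton of geraniol 1. C4 is set by asymmetric epoxidation (2). The C5 oxygen is removed by directed hydride opening (3), and C6 is oxidised to the aldehyde (4). No protecting group is needed in this branch.

## Roads not taken

**Alternative 1 (the most obvious):** cut C1=C10 itself.
- The forward key step would be ring-closing metathesis of triene A1.
- It would have to join a 1,1-disubstituted alkene bearing an allylic acetate to a second alkene and form a trisubstituted double bond inside a strained ten-membered ring.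
- The methylene lactone and the angelate would be present as competing olefins.
- The step is reversible, so ring strain favours oligomers, and the geometry rests on the ring alone.
- The chosen plan makes a σ bond irreversibly and settles the geometry afterwards under equilibrium control. Metathesis is kept only as a fallback.

**Alternative 2:** cut C6–C7 in the ring-closing step.
- The forward key step would be an intramolecular Barbier allylation of bromo aldehyde A2.
- It looks economical, but one high-dilution step would have to close the ring and set C6 and C7 together.
- The allyl metal is locked in the butenolide, so the unchelated chair leads to the C6 epimer, and inversion at a ring carbon of a cyclodecane is not realistic.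
- The C1=C10/C14 unit would still have to be built stereoselectively beforehand, at a cost of several reduction and differentiation steps.
- In the chosen plan the same bond is made between two fragments, where either C6 epimer can still be used.

**Alternative 3:** add the transannular bond C1–C6 and expand the ring.
- The terpene A3 would be converted into the hydroxy ketone A4. After 1,2-addition of a vinyl metal, an anionic oxy-Cope rearrangement would give cyclodecenone A5.
- The mapping of ten carbons is attractive.
- However, the chair transition state of the trans-dialkenyl carbinol gives the ring-trans alkene.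
- C6 emerges as a ketone next to C7.
- C8 carries no oxygen, and C11–C13 and the C14 oxygen are all missing.
- Repairing this costs more steps than the ring expansion saves.

Key step: step 12

Assumption: the organoindium and organochromium species are drawn as monomeric dihalides for bookkeeping only, and their spent forms are given as the simplest salts.

## Steps

Step 1
Reactants: 1 geraniol
Product: 2 (2S,3S)-2,3-epoxygeraniol
Conditions: Ti(OiPr)4 (5 mol %), L-(+)-DET (7 mol %), t-BuOOH, 4 Å MS, CH2Cl2, −20 °C
Reagents that add atoms: tert-butyl hydroperoxide, CC(C)(C)OO
Why: Sharpless asymmetric epoxidation of a primary allylic alcohol; the L-(+)-tartrate catalyst selects the alkene face that gives the 3S centre, which becomes C4, and the remote trisubstituted alkene is not directed and stays.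

Step 2
Reactants: 2 (2S,3S)-2,3-epoxygeraniol
Product: 3 (S)-3,7-dimethyloct-6-ene-1,3-diol
Conditions: Red-Al, THF, 0 °C; Rochelle salt work-up
Reagents that add atoms: none
Why: Hydroxyl-directed reductive opening of a 2,3-epoxy alcohol; the alkoxyaluminate delivers hydride to the proximal, non-quaternary carbon (C5) and gives the 1,3-diol, and the C4–O bond is not touched, so C4 stays S.

Step 3
Reactants: 3 (S)-3,7-dimethyloct-6-ene-1,3-diol
Product: 4 (S)-3-hydroxy-3,7-dimethyloct-6-enal
Conditions: TEMPO (10 mol %), PhI(OAc)2, CH2Cl2, rt
Reagents that add atoms: none
Why: Oxoammonium (TEMPO) oxidation takes the primary alcohol to the aldehyde and cannot oxidise the tertiary one; the neutral conditions should avoid dehydration of the β-hydroxy aldehyde.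

Step 4
Reactants: 5 acrolein; 6 2,3-dibromopropene
Product: 8 rac-5-bromohexa-1,5-dien-3-ol, via 2-bromoallylindium dibromide 7 (not isolated)
Conditions: In powder, THF–H2O (1:1), rt
Reagents that add atoms: none
Why: Barbier allylation in water; indium inserts only into the allylic C–Br bond and the allylindium adds 1,2 to the enal, forming C8–C9; no stereocontrol is asked because the next step resolves the alcohol.

Step 5
Reactants: 8 rac-5-bromohexa-1,5-dien-3-ol
Product: 9 (R)-5-bromohexa-1,5-dien-3-ol
Conditions: Ti(OiPr)4 (15 mol %), L-(+)-DIPT (20 mol %), t-BuOOH (0.6 equiv), 4 Å MS, CH2Cl2, −20 °C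
Reagents that add atoms: none
Why: Sharpless kinetic resolution of a secondary allylic alcohol; with L-(+)-DIPT the S enantiomer is epoxidised fast and the R enantiomer is left, which sets C8; the 2-bromoalkene is electron-poor and only homoallylic, so it is not attacked.

Step 6
Reactants: 9 (R)-5-bromohexa-1,5-dien-3-ol; 10 2-(bromomethyl)acrylic acid
Product: 11 (R)-5-bromohexa-1,5-dien-3-yl 2-(bromomethyl)acrylate
Conditions: DCC, DMAP (5 mol %), CH2Cl2, 0 °C
Reagents that add atoms: none
Why: Carbodiimide (Steglich) esterification; the C8–O bond is not broken, so C8 keeps its configuration, and low temperature with little DMAP limits attack of the amine on the allylic bromide.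

Step 7
Reactants: 11 (R)-5-bromohexa-1,5-dien-3-yl 2-(bromomethyl)acrylate
Product: 12 (R)-5-(2-bromoallyl)-3-(bromomethyl)furan-2(5H)-one
Conditions: second-generation Ru–NHC benzylidene catalyst (5 mol %), CH2Cl2, reflux, 0.01 M
Reagents that add atoms: none
Why: Ring-closing metathesis of an allylic acrylate to an α-substituted butenolide (C7=C11); closure of the unstrained five-membered ring is fast and the 2-bromoalkene is inert to the carbene.

Step 8
Reactants: 4 (S)-3-hydroxy-3,7-dimethyloct-6-enal; 12 (R)-5-(2-bromoallyl)-3-(bromomethyl)furan-2(5H)-one
Product: 14 (4R,5R)-5-(2-bromoallyl)-4-[(1R,3S)-1,3-dihydroxy-3,7-dimethyloct-6-enyl]-3-methylenedihydrofuran-2(3H)-one (C4 S, C6 R, C8 R, C7–H/C8–H trans), via butenolide allylindium dibromide 13 (not isolated)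
Conditions: In powder, THF–H2O (1:1), rt
Reagents that add atoms: none
Why: Barbier allylation with a 3-(bromomethyl)butenolide, a known way to β-(1-hydroxyalkyl)-α-methylene lactones; the allylindium reacts at C7 (SE2') on the face anti to the C9 chain, which sets C7 trans to C8 and moves the double bond to C11=C13. The free C4–OH should bind indium together with the aldehyde oxygen, which puts C5 axial in the six-membered transition state and should give the 6R carbinol; the vinylic bromide is inert to indium.

Step 9
Reactants: 14 seco-diol; 15 angelic acid
Product: 17 6-O-angelate of 14, via angelic 2,4,6-trichlorobenzoic anhydride 16 (not isolated)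
Conditions: 15, 2,4,6-trichlorobenzoyl chloride, Et3N, toluene, rt; then 14, 80 °C
Reagents that add atoms: none
Why: Yamaguchi-type mixed-anhydride esterification run without DMAP, the usual way to transfer an angeloyl group without Z-to-E isomerisation; only the secondary C6–OH is acylated and the tertiary C4–OH is too hindered.

Step 10
Reactants: 17 6-O-angelate
Product: 18 4-O-triethylsilyl ether of 17
Conditions: TESOTf, 2,6-lutidine, CH2Cl2, −78 to 0 °C
Reagents that add atoms: triethylsilyl trifluoromethanesulfonate, CC[Si](CC)(CC)OS(=O)(=O)C(F)(F)F
Why: Silylation of a tertiary alcohol with a silyl triflate; it prevents the C4–OH from closing a five-membered lactol on the C1 aldehyde that is made next.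

Step 11
Reactants: 18 silyl ether
Product: 20 C1 aldehyde (4-silyloxy-6-angeloyloxy seco-aldehyde with the 2-bromoallyl group on C8), via secondary ozonide 19 (not isolated)
Conditions: O3, CH2Cl2, −78 °C, Sudan III as end-point indicator; then Me2S, −78 °C to rt
Reagents that add atoms: ozone, [O-][O+]=O
Why: Chemoselective ozonolysis; the isopropylidene alkene is by far the most electron-rich of the four C=C bonds (the others are a 2-bromoalkene and two acrylate-type alkenes), so one equivalent of ozone should cleave only this one.

Step 12
Reactants: 20 C1 aldehyde
Product: 22 (4S,6R,7S,8R)-1-hydroxy-10(14)-methylene macrocycle (both C1 epimers), via alkenylchromium dichloride 21 (not isolated)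
Conditions: CrCl2 (10 equiv), NiCl2 (10 mol %), DMSO–THF, rt, slow addition of 20 to a final 1 mM
Reagents that add atoms: none
Why: Nozaki–Hiyama–Kishi reaction: Ni(0) inserts into the C10–Br bond, transmetallation gives the alkenylchromium(III) species 21, and this adds to the C1 aldehyde; the closest known reaction type is the Ni/Cr closure of nine- and ten-membered carbocycles from 2-haloallyl aldehydes. The ring that closes is the ten-membered carbocycle C1–C10, by a 10-exo-trig attack of C10 on the carbonyl carbon C1. The one new stereocentre, C1, is under no reliable control and needs none, because both epimers lose it in step 14. The step needs chemoselectivity and closure in preference to oligomerisation. Alkenylchromium reagents add to aldehydes only, so lactone, angelate, methylene group and silyl ether should survive, and C10–Br is the only carbon–halogen bond left. High dilution favours closure, the trans-lactone at C7–C8 removes two rotors from the chain, and the exocyclic sp2 centre at C10 takes one inward hydrogen out of the ring. The addition is irreversible, so ring strain cannot reopen the product as it can in a metathesis.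

Step 13
Reactants: 22 macrocyclic allylic alcohol
Product: 23 1-O-acetate of 22 (both C1 epimers)
Conditions: Ac2O, pyridine, DMAP (cat.), CH2Cl2, 0 °C to rt
Reagents that add atoms: acetic anhydride, CC(=O)OC(C)=O
Why: Standard acetylation of the only free hydroxyl group; the acetyl group introduced here is the one found at C14 in the target.

Step 14
Reactants: 23 secondary allylic acetate
Product: 24 4-O-triethylsilyl ether of the target (C14 acetate, ring-cis C1=C10)
Conditions: PdCl2(MeCN)2 (10 mol %), THF, rt
Reagents that add atoms: none
Why: Pd(II)-catalysed [3,3] allylic acetate transposition (cyclisation-induced rearrangement): Pd binds C10=C14, the acetate carbonyl attacks C14, and the six-membered acetoxonium ion opens at C1–O. The shift is reversible and should drain both C1 epimers into the primary acetate with the more substituted alkene; the chair with C2 equatorial places C2 trans to C14 and cis to C9, which is also the less strained cyclodecene.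

Step 15
Reactants: 24 silyl ether of the target
Product: 25 target, (4S,6R,7S,8R)-14-acetoxy-6-angeloyloxy-4-hydroxygermacra-1(10)E-ring-cis,11(13)-dien-12,8-olide
Conditions: HF·pyridine, pyridine–THF, 0 °C to rt
Reagents that add atoms: none
Why: Fluoride-mediated desilylation under buffered conditions; acetate, angelate, lactone and the tertiary alcohol are stable and no stereocentre is touched.

## Compound list

1 | geraniol | CC(C)=CCC/C(C)=C/CO | starting material
2 | (2S,3S)-2,3-epoxygeraniol | CC(C)=CCC[C@]1(C)O[C@H]1CO | intermediate
3 | (S)-3,7-dimethyloct-6-ene-1,3-diol | CC(C)=CCC[C@](C)(O)CCO | intermediate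
4 | (S)-3-hydroxy-3,7-dimethyloct-6-enal | CC(C)=CCC[C@](C)(O)CC=O | intermediate
5 | acrolein | C=CC=O | starting material
6 | 2,3-dibromopropene | C=C(Br)CBr | starting material
7 | 2-bromoallylindium dibromide (not isolated) | C=C(Br)C[In](Br)Br | intermediate
8 | rac-5-bromohexa-1,5-dien-3-ol | C=CC(O)CC(Br)=C | intermediate
9 | (R)-5-bromohexa-1,5-dien-3-ol | C=C[C@H](O)CC(Br)=C | intermediate
10 | 2-(bromomethyl)acrylic acid | C=C(CBr)C(=O)O | starting material
11 | (R)-5-bromohexa-1,5-dien-3-yl 2-(bromomethyl)acrylate | C=C[C@@H](CC(Br)=C)OC(=O)C(=C)CBr | intermediate
12 | (R)-5-(2-bromoallyl)-3-(bromomethyl)furan-2(5H)-one | BrCC1=C[C@@H](CC(Br)=C)OC1=O | intermediate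
13 | butenolide allylindium dibromide (not isolated) | Br[In](Br)CC1=C[C@@H](CC(Br)=C)OC1=O | intermediate
14 | seco-diol, (4R,5R)-5-(2-bromoallyl)-4-[(1R,3S)-1,3-dihydroxy-3,7-dimethyloct-6-enyl]-3-methylenedihydrofuran-2(3H)-one | C=C1C(=O)O[C@H](CC(Br)=C)[C@H]1[C@H](O)C[C@@](C)(O)CCC=C(C)C | intermediate
15 | angelic acid | C/C=C(/C)C(=O)O | starting material
16 | angelic 2,4,6-trichlorobenzoic anhydride (not isolated) | C/C=C(/C)C(=O)OC(=O)c1c(Cl)cc(Cl)cc1Cl | intermediate
17 | 6-O-angelate of 14 | C=C1C(=O)O[C@H](CC(Br)=C)[C@H]1[C@H](OC(=O)/C(C)=C\C)C[C@@](C)(O)CCC=C(C)C | intermediate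
18 | 4-O-triethylsilyl ether of 17 | C=C1C(=O)O[C@H](CC(Br)=C)[C@H]1[C@H](OC(=O)/C(C)=C\C)C[C@@](C)(O[Si](CC)(CC)CC)CCC=C(C)C | intermediate
19 | secondary ozonide of 18 (not isolated) | C=C1C(=O)O[C@H](CC(Br)=C)[C@H]1[C@H](OC(=O)/C(C)=C\C)C[C@@](C)(O[Si](CC)(CC)CC)CCC2OOC(C)(C)O2 | intermediate
20 | C1 aldehyde | C=C1C(=O)O[C@H](CC(Br)=C)[C@H]1[C@H](OC(=O)/C(C)=C\C)C[C@@](C)(O[Si](CC)(CC)CC)CCC=O | intermediate
21 | alkenylchromium dichloride (not isolated) | C=C1C(=O)O[C@H](CC(=C)[Cr](Cl)Cl)[C@H]1[C@H](OC(=O)/C(C)=C\C)C[C@@](C)(O[Si](CC)(CC)CC)CCC=O | intermediate
22 | macrocyclic allylic alcohol, both C1 epimers | C=C1C(=O)O[C@@H]2CC(=C)C(O)CC[C@](C)(O[Si](CC)(CC)CC)C[C@@H](OC(=O)/C(C)=C\C)[C@@H]12 | intermediate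
23 | macrocyclic secondary allylic acetate, both C1 epimers | C=C1C(=O)O[C@@H]2CC(=C)C(OC(C)=O)CC[C@](C)(O[Si](CC)(CC)CC)C[C@@H](OC(=O)/C(C)=C\C)[C@@H]12 | intermediate
24 | 4-O-triethylsilyl ether of the target | C=C1C(=O)O[C@@H]2C/C(COC(C)=O)=C\CC[C@](C)(O[Si](CC)(CC)CC)C[C@@H](OC(=O)/C(C)=C\C)[C@@H]12 | intermediate
25 | CNP0270682.1 | C=C1C(=O)O[C@@H]2C/C(COC(C)=O)=C\CC[C@](C)(O)C[C@@H](OC(=O)/C(C)=C\C)[C@@H]12 | target

## Step count and least certain steps

Total step count: 15. Longest linear sequence: 12 steps (steps 4–15). Steps 1–3 form the second branch.

**Step 12 (key step).** Oxidative addition of the hindered 2-bromoalkene to nickel may be slow. Protodebromination and intermolecular coupling could then outrun the closure, which also has to pay the transannular strain of the ten-membered ring. The fallback sets out from 18 and changes the bond-forming logic: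
- Stille coupling of the vinylic bromide with (tributylstannyl)methanol would give the 2-(hydroxymethyl)allyl compound F1.
- Acetylation would give the allylic acetate F2.
- Ring-closing metathesis between the 1,1-disubstituted alkene and the isopropylidene end, with loss of a volatile alkene, would come back to the route at 24.

**Step 8.** Facial selectivity at the aldehyde may be poor. The chelated transition state (C5 axial) competes with the unchelated chair (C5 equatorial), which leads to the C6 epimer. The fallback sets out from 4 and accepts the unchelated pathway:
- Silylation of the tertiary alcohol would give the silyloxy aldehyde F3.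
- The same Barbier coupling with 12 should then give the 6S alcohol F4.
- A Mitsunobu esterification with 15 would install the angelate with inversion and come back to the route at 18.

**Step 14.** The transposition may stop at an equilibrium mixture. Palladium may also ionise the allylic acetate, with loss of geometry or elimination to a diene. The fallback sets out from 22. An oxorhenium-catalysed 1,3-transposition of the free allylic alcohol would give the primary allylic alcohol F5, and acetylation of F5 comes back to the route at 24.

**Step 9.** Acylation of the hindered C6–OH may be slow enough that Z-to-E isomerisation of the angeloyl group sets in. Reversible amine addition to the methylene lactone may do the same. The fallback sets out from 14. Esterification with 2-[bis(2,2,2-trifluoroethoxy)phosphoryl]propanoic acid would give the phosphonate ester F6. A Still–Gennari olefination with acetaldehyde (K2CO3, 18-crown-6) would then build the Z-alkene in place and come back to the route at 17.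

**Step 11.** Over-oxidation is possible if ozone also attacks the 2-bromoalkene or the angelate once the end point is passed. The fallback sets out from 18. Epoxidation with one equivalent of peracid should take only the isopropylidene alkene and give the epoxide F7. Periodic acid cleavage of F7 comes back to the route at 20.

## Further compounds

F1 | step 12 | 2-(hydroxymethyl)allyl compound from 18 | C=C1C(=O)O[C@H](CC(=C)CO)[C@H]1[C@H](OC(=O)/C(C)=C\C)C[C@@](C)(O[Si](CC)(CC)CC)CCC=C(C)C
F2 | step 12 | allylic acetate, metathesis precursor | C=C1C(=O)O[C@H](CC(=C)COC(C)=O)[C@H]1[C@H](OC(=O)/C(C)=C\C)C[C@@](C)(O[Si](CC)(CC)CC)CCC=C(C)C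
F3 | step 8 | (S)-3,7-dimethyl-3-(triethylsilyloxy)oct-6-enal | CC(C)=CCC[C@](C)(O[Si](CC)(CC)CC)CC=O
F4 | step 8 | 6S alcohol, C6 epimer of the 4-O-silyl seco-alcohol | C=C1C(=O)O[C@H](CC(Br)=C)[C@H]1[C@@H](O)C[C@@](C)(O[Si](CC)(CC)CC)CCC=C(C)C
F5 | step 14 | macrocyclic primary allylic alcohol (C14–OH, ring-cis C1=C10) | C=C1C(=O)O[C@@H]2C/C(CO)=C\CC[C@](C)(O[Si](CC)(CC)CC)C[C@@H](OC(=O)/C(C)=C\C)[C@@H]12
F6 | step 9 | 6-O-[2-bis(2,2,2-trifluoroethoxy)phosphorylpropanoate] of 14 | C=C1C(=O)O[C@H](CC(Br)=C)[C@H]1[C@H](OC(=O)C(C)P(=O)(OCC(F)(F)F)OCC(F)(F)F)C[C@@](C)(O)CCC=C(C)C
F7 | step 11 | terminal epoxide of 18 | C=C1C(=O)O[C@H](CC(Br)=C)[C@H]1[C@H](OC(=O)/C(C)=C\C)C[C@@](C)(O[Si](CC)(CC)CC)CCC2OC2(C)C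
A1 | alternative 1 | triene for ring-closing metathesis at C1=C10 | C=C1C(=O)O[C@H](CC(=C)COC(C)=O)[C@H]1[C@H](OC(=O)/C(C)=C\C)C[C@@](C)(O)CCC=C
A2 | alternative 2 | bromo aldehyde for intramolecular Barbier closure at C6–C7 | O=CC[C@@](C)(O)CC/C=C(/COC(C)=O)C[C@H]1OC(=O)C(CBr)=C1
A3 | alternative 3 | (1S,4R)-p-mentha-2,8-dien-1-ol | C[C@@]1(O)C=C[C@H](C(C)=C)CC1
A4 | alternative 3 | (2S,5S)-5-hydroxy-5-methyl-2-(prop-1-en-2-yl)cyclohexanone | O=C1C[C@@](C)(O)CC[C@H]1C(C)=C
A5 | alternative 3 | (S,E)-3-hydroxy-3,7-dimethylcyclodec-6-enone (ring-trans alkene) | O=C1CCC/C(C)=C/CC[C@](C)(O)C1
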